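Count amounts first: taking one of each per target, elm's first nucleophile covers 42.0% of its substrate and maple's 60.0%.

the same everywhere: first nucleophile 0.336 M

| run | substrate | second nucleophile | remark | time |
|---|---|---|---|---|
| epsilon | 0.56 M | 0.75 M | run made earlier |  |
| gamma | 0.56 M | 0.85 M | run made earlier |  |
| theta | 0.56 M | 1 M | run made earlier |  |
| zeta | 0.74 M | 1.12 M | run made earlier |  |
| elm | 0.80 M | 0.600 M |  | 0.80 min |
| maple | 0.56 M | 1.12 M |  | 2.5 min |

| epsilon: time / s | epsilon: target / % | gamma: time / s | gamma: target / % | theta: time / s | theta: target / % | zeta: time / s | zeta: target / % |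
|---|---|---|---|---|---|---|---|
| 10.0 | 8.1 | 10.0 | 10.3 | 20.0 | 17.3 | 10.0 | 8.4 |
| 25.0 | 22.6 | 15.0 | 13.5 | 40.0 | 26.5 | 15.0 | 13.6 |
| 50.0 | 31.5 | 30.0 | 24.9 | 60.0 | 31.0 | 30.0 | 21.6 |
| 80.0 | 34.5 | 60.0 | 31.2 | 80.0 | 30.9 | 60.0 | 27.4 |
| 120 | 35.3 | 120 | 33.6 | 120 | 31.6 | 120 | 28.0 |

(each reading ± 0.5 percentage points)

- the winner by amount of target, in percent of the substrate charged; "neither" if no more than 2 percentage points parts them (elm / maple / neither)
- how much target is there at the end, in percent of the substrate charged: elm
- how much target is there at the end, in percent of the substrate charged: maple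

- what was read earlier has a scatter of 0.5 percentage points, one standard deviation

How much of the used substrate becomes target? Divide the rate of target by the rate of all other substrate loss, and time drops out. I take that ratio as first nucleophile over a rival concentration: the level of first nucleophile at which target takes half of the substrate used.

Read it from a plateau: multiply substrate not become target, per target, by the mean first nucleophile of the run. Epsilon gives 0.435 M. Theta, with more second nucleophile, gives 0.536 M. Extend that line. The rival concentration at elm's second nucleophile is 0.374 M, and at maple's it is 0.584 M.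

Is elm finished at 48 s? Epsilon stood at 89.2% of its plateau at 50.0 s, so apply that fraction to elm. Count maple as finished, since 150 s lies beyond the last reading at 120 s.

My reckoning then gives elm 31.9% and maple 30.1%. The gap of 1.8 percentage points is less than the margin of 2 points, so I say neither.

The forecast differs: elm, with 34.5% for elm and 29.3% for maple. Its ground: “The plateaus fall as the second nucleophile rises, so the two nucleophiles compete for the substrate.”

The flask gives neither: elm 30.0%, maple 29.5%.

    substrate → intermediate (k = 2.70 min⁻¹)
    first nucleophile + intermediate → target (k = 17.0 L mol⁻¹ min⁻¹)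
    second nucleophile + intermediate → other capture product (k = 7.00 L mol⁻¹ min⁻¹)
    target → over-reaction product (k = 0.0280 min⁻¹)
    intermediate → side product (k = 2.10 min⁻¹)

In elm, first nucleophile stands at 0.0926 M at 0.800 min, and its share against 0.374 M falls from 47.3% at the start to 19.8%. In elm, the rate of intermediate capture by second nucleophile over that by first nucleophile rises from 0.91 at 0.216 min to 1.6 at 0.800 min. Now take the neighbour flask, elm with 0.48 M of substrate: the same 0.374 M gives 35.8%, and the computed neighbour holds 34.3%.

The numbers in the tables are calculated from invented constants; the scatter is artificial.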